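**Retrosynthetic overview**

Ring atoms: C1 (quaternary, two prenyl groups), C2 (enol OH), C3 (CH3), C4 (C=O), C5 (benzoyl), C6 (enol OH). The strategy rests on the benzoylated β-triketone array C4(=O)–C5(COPh)–C6(OH), which is carried as a 3-phenylisoxazole fused across C5–C6 (isoxazole O on C6, the C=N carbon is the benzoyl carbon) and so has no acidic hydrogen.
Target ⇐ primary enaminone (hydrolysis of C–NH2 to C–OH) ⇐ fused 1,2-benzoxazol-4-one (reductive N–O cleavage).
Key disconnection C3–C4: Dieckmann closure of an ethyl ketone enolate onto the isoxazole-4-carboxylate; this closes the carbocycle, the only ring made (the isoxazole and phenyl rings are bought).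
Diprenyl keto ester ⇐ 5-(2-oxobutyl)isoxazole ester (double C-prenylation at C1) ⇐ methyl 5-methyl-3-phenylisoxazole-4-carboxylate plus a propanoyl Weinreb amide (lateral acylation of the 5-methyl group, the future C1) ⇐ the commercial acid.

Key step: step 4

Remark: the enolised di- and triketones (Dieckmann product, enaminone, target) are each written as one tautomer although the tautomers interconvert, and the target has no stereocentre.

**Route**

Step 1
Reactants: 1 5-methyl-3-phenylisoxazole-4-carboxylic acid
Product: 3 methyl 5-methyl-3-phenylisoxazole-4-carboxylate, via potassium carboxylate 2 (not isolated)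
Conditions: K2CO3 (1.5 equiv), MeI (1.5 equiv), DMF, 23 °C
Reagents that add atoms: iodomethane, CI
Why: SN2 O-methylation of the carboxylate (carboxylate alkylation) avoids acyl substitution at an acid flanked by phenyl and methyl groups, and the 3,4,5-trisubstituted isoxazole is inert to K2CO3.

Step 2
Reactants: 3 methyl 5-methyl-3-phenylisoxazole-4-carboxylate; 4 N-methoxy-N-methylpropanamide
Product: 7 methyl 5-(2-oxobutyl)-3-phenylisoxazole-4-carboxylate, via lithiated ester 5 (not isolated), via tetrahedral lithium adduct 6 (not isolated)
Conditions: LiN(iPr)2 (1.1 equiv), THF, −78 °C (3 added to the base); 4 (1.2 equiv), −78 to −40 °C; AcOH, then H2O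
Reagents that add atoms: N-methoxy-N-methylpropanamide (4), CCC(=O)N(C)OC
Why: The 5-methyl group is the vinylogous α-position of the 4-ester, so LiN(iPr)2 should deprotonate it (lateral metalation) and the anion should add once to the amide (Weinreb ketone synthesis), the chelated adduct 6 holding the ketone back until the quench so that the acidic product neither protonates unreacted anion nor is acylated twice, as an acid chloride would allow.

Step 3
Reactants: 7 methyl 5-(2-oxobutyl)-3-phenylisoxazole-4-carboxylate; 8 1-bromo-3-methylbut-2-ene (prenyl bromide)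
Product: 10 methyl 5-[1,1-bis(3-methylbut-2-enyl)-2-oxobutyl]-3-phenylisoxazole-4-carboxylate, via monoprenyl ketone 9 (not isolated)
Conditions: Cs2CO3 (3 equiv), 8 (2.6 equiv, present from the start), MeCN, 0 to 23 °C
Reagents that add atoms: 1-bromo-3-methylbut-2-ene (8), CC(C)=CCBr
Why: The methylene between the ketone and the electron-poor isoxazole is the only position acidic enough for Cs2CO3, and the soft allylic bromide should alkylate its enolate at carbon twice by SN2 (enolate C-alkylation), the excess bromide intercepting the enolate before it can add to the neighbouring ester; the new quaternary carbon is not a stereocentre because both groups are the same.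

Step 4
Reactants: 10 methyl 5-[1,1-bis(3-methylbut-2-enyl)-2-oxobutyl]-3-phenylisoxazole-4-carboxylate
Product: 13 6-hydroxy-5-methyl-7,7-bis(3-methylbut-2-enyl)-3-phenyl-1,2-benzoxazol-4(7H)-one, via lithium ketone enolate 11 (not isolated), via lithium dionate 12 (not isolated)
Conditions: LiN(SiMe3)2 (2.3 equiv), THF, −78 to 23 °C; then 1 M HCl, 0 °C
Reagents that add atoms: none
Why: LiN(SiMe3)2 deprotonates the ethyl ketone at its CH2 group (future C3), the only enolisable position because C1 is quaternary and the 3-phenylisoxazole has no acidic hydrogen, to give enolate 11; C3 then adds to the ester carbonyl on isoxazole C4 (future C4), LiOMe is expelled, and the acidic dione is carried on to its lithium salt 12 by the second equivalent of base. The closest known reaction type is the Dieckmann (intramolecular Claisen) condensation of a ketone enolate with an ortho-placed aryl ester, as in the closure of methyl 2-(2-oxoalkyl)benzoates to naphthalene-1,3-diols. The carbocycle closes in the 6-(enolexo)-exo-trig mode, helped by the two prenyl groups on C1 (Thorpe–Ingold effect) and by the cis placement of both arms on the isoxazole C4=C5 bond. No stereocentre is formed, since C1 carries two identical groups and C3 ends as an sp2 carbon. The selectivity needed is C- over O-acylation of the enolate (both six-membered); it is secured thermodynamically, because LiOMe reopens the enol lactone to the keto ester whereas the C-acylated product is withdrawn as the stabilised salt 12, and the low temperature with a poorly nucleophilic amide base limits retro-Claisen loss of the propanoyl group.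

Step 5
Reactants: 13 6-hydroxy-5-methyl-7,7-bis(3-methylbut-2-enyl)-3-phenyl-1,2-benzoxazol-4(7H)-one
Product: 14 2-[amino(phenyl)methylidene]-5-hydroxy-4-methyl-6,6-bis(3-methylbut-2-enyl)cyclohex-4-ene-1,3-dione
Conditions: Mo(CO)6 (1.2 equiv), MeCN/H2O (10:1), 80 °C
Reagents that add atoms: none
Why: Zerovalent molybdenum coordinates the isoxazole nitrogen and inserts into the weak N–O bond of the 4-acylisoxazole, water supplying the two hydrogens (reductive isoxazole ring opening to a β-enaminoketone), while the trisubstituted prenyl alkenes, which catalytic hydrogenolysis would reduce, should not be touched.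

Step 6
Reactants: 14 2-[amino(phenyl)methylidene]-5-hydroxy-4-methyl-6,6-bis(3-methylbut-2-enyl)cyclohex-4-ene-1,3-dione
Product: 16 2-benzoyl-3,5-dihydroxy-6-methyl-4,4-bis(3-methylbut-2-enyl)cyclohexa-2,5-dien-1-one (CNP0132199.0), via disodium salt 15 (not isolated)
Conditions: 2 M aq. NaOH, THF/MeOH, 60 °C; then 1 M HCl to pH 3, 0 °C
Reagents that add atoms: water, O
Why: Hydroxide adds to the enamine carbon of the vinylogous amide and ammonia is expelled (addition–elimination hydrolysis of a 2-(aminomethylidene)-1,3-dione to the β-triketone), the product being shielded from retro-Claisen cleavage as its dianion 15, and the alkaline medium followed by a brief cold acidification should spare the acid-sensitive prenyl groups.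

**Compound list**

1 | 5-methyl-3-phenylisoxazole-4-carboxylic acid | Cc1onc(-c2ccccc2)c1C(=O)O | starting material
2 | potassium 5-methyl-3-phenylisoxazole-4-carboxylate | Cc1onc(-c2ccccc2)c1C(=O)[O-].[K+] | intermediate, not isolated
3 | methyl 5-methyl-3-phenylisoxazole-4-carboxylate | Cc1onc(-c2ccccc2)c1C(=O)OC | intermediate
4 | N-methoxy-N-methylpropanamide | CCC(=O)N(C)OC | starting material
5 | methyl 5-(lithiomethyl)-3-phenylisoxazole-4-carboxylate | [Li]Cc1onc(-c2ccccc2)c1C(=O)OC | intermediate, not isolated
6 | lithium 1-[4-(methoxycarbonyl)-3-phenylisoxazol-5-yl]-2-[methoxy(methyl)amino]butan-2-olate (racemic) | CCC(O[Li])(Cc1onc(-c2ccccc2)c1C(=O)OC)N(C)OC | intermediate, not isolated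
7 | methyl 5-(2-oxobutyl)-3-phenylisoxazole-4-carboxylate | CCC(=O)Cc1onc(-c2ccccc2)c1C(=O)OC | intermediate
8 | 1-bromo-3-methylbut-2-ene (prenyl bromide) | CC(C)=CCBr | starting material
9 | methyl 5-[1-(3-methylbut-2-enyl)-2-oxobutyl]-3-phenylisoxazole-4-carboxylate (racemic) | CCC(=O)C(CC=C(C)C)c1onc(-c2ccccc2)c1C(=O)OC | intermediate, not isolated
10 | methyl 5-[1,1-bis(3-methylbut-2-enyl)-2-oxobutyl]-3-phenylisoxazole-4-carboxylate | CCC(=O)C(CC=C(C)C)(CC=C(C)C)c1onc(-c2ccccc2)c1C(=O)OC | intermediate
11 | lithium (Z)-enolate of 10 (Z geometry expected for a ketone with a bulky α-quaternary group) | C/C=C(\O[Li])C(CC=C(C)C)(CC=C(C)C)c1onc(-c2ccccc2)c1C(=O)OC | intermediate, not isolated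
12 | lithium salt of 13 (lithium 5-methyl-7,7-bis(3-methylbut-2-enyl)-4-oxo-3-phenyl-4,7-dihydro-1,2-benzoxazol-6-olate) | CC1=C(O[Li])C(CC=C(C)C)(CC=C(C)C)c2onc(-c3ccccc3)c2C1=O | intermediate, not isolated
13 | 6-hydroxy-5-methyl-7,7-bis(3-methylbut-2-enyl)-3-phenyl-1,2-benzoxazol-4(7H)-one | CC1=C(O)C(CC=C(C)C)(CC=C(C)C)c2onc(-c3ccccc3)c2C1=O | intermediate
14 | 2-[amino(phenyl)methylidene]-5-hydroxy-4-methyl-6,6-bis(3-methylbut-2-enyl)cyclohex-4-ene-1,3-dione | CC1=C(O)C(CC=C(C)C)(CC=C(C)C)C(=O)C(=C(N)c2ccccc2)C1=O | intermediate
15 | disodium salt of 16 | CC(C)=CCC1(CC=C(C)C)C([O-])=C(C)C(=O)C(C(=O)c2ccccc2)=C1[O-].[Na+].[Na+] | intermediate, not isolated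
16 | 2-benzoyl-3,5-dihydroxy-6-methyl-4,4-bis(3-methylbut-2-enyl)cyclohexa-2,5-dien-1-one (CNP0132199.0) | CC(C)=CCC1(CC=C(C)C)C(O)=C(C)C(=O)C(C(=O)c2ccccc2)=C1O | target

**Step count and risks**

Total steps: 6. Longest linear sequence: 6 steps (1 to 16).

Steps most likely to fail:

Step 3. In the second alkylation, which creates the quaternary carbon, the hindered enolate may react at oxygen instead of carbon, and the enolate oxygen may close onto the neighbouring methyl ester before it is alkylated. The fallback sets out from 7 and comes back at 10. It replaces the SN2 alkylation by a Tsuji–Trost allylation under neutral conditions: 7 is heated with methyl 3-methylbut-2-enyl carbonate F1 (made from 3-methylbut-2-en-1-ol and methyl chloroformate, pyridine, CH2Cl2) and Pd(PPh3)4 (5 mol %) in THF at 50 °C, passing through 9. Zerovalent palladium re-ionises any O-allylated material, so the mixture should drain to the C-alkylated product. The bulky stabilised nucleophile should attack the unsubstituted terminus of the 1,1-dimethylallyl palladium complex and give the linear prenyl group. The only base is the methoxide released from F1, which is degenerate with the methyl ester and would reopen a lactone.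

Step 4. The enolate may close through oxygen without re-equilibrating, or methoxide may attack the crowded ketone and detach the propanoyl group before the ring closes. The fallback sets out from 10 and comes back at 13. The methyl ester is cleaved by SN2 demethylation (LiI, EtOAc, reflux, then dilute acid), which does not depend on attack at the hindered acyl carbon, to give 5-[1,1-bis(3-methylbut-2-enyl)-2-oxobutyl]-3-phenylisoxazole-4-carboxylic acid F2. This is converted into its pentafluorophenyl ester F3 (C6F5OH, EDC·HCl, DMAP cat., CH2Cl2). The ring is then closed by soft enolisation and direct C-acylation of the ketone (MgBr2·OEt2, iPr2NEt, CH2Cl2, 23 °C). No alkoxide is released in this closure and the magnesium chelate favours reaction at carbon.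

Step 6. Addition of hydroxide to the hindered, anionic enaminone may be slow, so that forcing conditions bring retro-Claisen loss of the benzoyl group, or acidification may cyclise a prenyl group onto an enol oxygen. The fallback sets out from 14 and comes back at 16. The nitrogen is first turned into a better leaving group: Boc2O (3 equiv), DMAP (cat.), Et3N, CH2Cl2 should give tert-butyl N-{[4-(tert-butoxycarbonyloxy)-3-methyl-5,5-bis(3-methylbut-2-enyl)-2,6-dioxocyclohex-3-en-1-ylidene](phenyl)methyl}carbamate F4. LiOH in THF/H2O at 0 to 23 °C should then remove the enol carbonate and displace tert-butyl carbamate by addition–elimination, the vinylogous counterpart of cleaving an N-Boc-activated primary amide. Acidification with aqueous citric acid at 0 °C gives 16.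

**Further compounds**

F1 | step 3 | methyl 3-methylbut-2-enyl carbonate | COC(=O)OCC=C(C)C
F2 | step 4 | 5-[1,1-bis(3-methylbut-2-enyl)-2-oxobutyl]-3-phenylisoxazole-4-carboxylic acid | CCC(=O)C(CC=C(C)C)(CC=C(C)C)c1onc(-c2ccccc2)c1C(=O)O
F3 | step 4 | pentafluorophenyl 5-[1,1-bis(3-methylbut-2-enyl)-2-oxobutyl]-3-phenylisoxazole-4-carboxylate | CCC(=O)C(CC=C(C)C)(CC=C(C)C)c1onc(-c2ccccc2)c1C(=O)Oc1c(F)c(F)c(F)c(F)c1F
F4 | step 6 | tert-butyl N-{[4-(tert-butoxycarbonyloxy)-3-methyl-5,5-bis(3-methylbut-2-enyl)-2,6-dioxocyclohex-3-en-1-ylidene](phenyl)methyl}carbamate | CC1=C(OC(=O)OC(C)(C)C)C(CC=C(C)C)(CC=C(C)C)C(=O)C(=C(NC(=O)OC(C)(C)C)c2ccccc2)C1=O
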